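**Assumption:** the SMILES is taken as drawn, i.e. (2S,3S,6S,10R) with tertiary Br at C3 and secondary Cl at C2. Chamigrene-style locants are used for every intermediate (ring B = C1–C5, spiro = C6, ring A = C7–C11), even where strict lowest-locant rules would renumber.

## Retrosynthetic overview

1. Obtusane (12) ⇐ methylenation of the C7 ketone of 11; 11 ⇐ BrCl addition and 1,2-halogen interchange on the ring-B alkene of 9.
2. 9 ⇐ catalyst-controlled desymmetrising isomerisation of the 3-methylidene ketone 8 (sets spiro C6) ⇐ symmetric spiro-diketone 7.
3. 7 ⇐ spirodienone 5 ⇐ enantioselective bromonium-triggered dearomative ipso-cyclisation of anisole 4 (sets C10, makes the C6–C11 bond).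
4. 4 ⇐ p-anisaldehyde + homoprenyl Grignard + benzyl chloroformate.
5. Ring order: ring B is the anisole ring throughout; ring A closes onto it in the dearomatisation; ring B is then reduced and re-functionalised.

## Route

**Step 1**
Reactants: 1 (4-methoxybenzaldehyde), 2 (5-bromo-2-methylpent-2-ene), 3 (benzyl chloroformate)
Product: 4, rac-benzyl 1-(4-methoxyphenyl)-5-methylhex-4-en-1-yl carbonate
Conditions: 2, Mg, THF; add 1, 0 °C; then 3, 0 °C → rt
Reagents that add atoms: benzyl chloroformate (3), O=C(Cl)OCc1ccccc1
Why: Grignard 1,2-addition followed by in-situ O-acylation of the magnesium alkoxide gives a carbonate whose oxygen cannot trap the later cation as a bromo-tetrahydropyran and which is removable by hydrogenolysis; the C7 centre is racemic and is erased in step 4.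

**Step 2 (key step)**
Reactants: 4
Product: 5, benzyl (10R)-10-bromo-11,11-dimethyl-3-oxospiro[5.5]undeca-1,4-dien-7-yl carbonate (both C7 epimers)
Conditions: DBDMH (1.1 equiv), chiral BINOL-derived thiophosphoramide Lewis base (10 mol%, enantiomer giving 10R), toluene/CH2Cl2, −90 → −78 °C; then aq. NaHCO3/Na2S2O3
Reagents that add atoms: 1,3-dibromo-5,5-dimethylhydantoin, CC1(C)N(Br)C(=O)N(Br)C1=O
Why: Proposed new method: the chiral Lewis base·Br+ complex forms the bromonium on one face of the trisubstituted alkene (sets C10), the tertiary terminus C11 is captured in a six-membered chair transition state by the anisole ipso carbon (the only ring position para to OMe; ortho attack would need a seven-membered ring at carbons meta to OMe), and the O-methyl oxocarbenium loses methyl to give the dienone; the closest known reactions are catalytic asymmetric arene-terminated bromo-polyene cyclisation and ipso-halocyclisation of p-anisyl alkynes to spirodienones.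

**Step 3**
Reactants: 5
Product: 6, (10R)-10-bromo-7-hydroxy-11,11-dimethylspiro[5.5]undecan-3-one (both C7 epimers)
Conditions: H2 (1 atm), 10% Pd/C, EtOAc, rt
Reagents that add atoms: none
Why: Heterogeneous hydrogenation saturates both dienone C=C bonds and hydrogenolyses the benzyl carbonate (loss of toluene and CO2) in one operation, while the neopentyl secondary bromide is slow to cleave under neutral conditions.

**Step 4**
Reactants: 6
Product: 7, (10R)-10-bromo-11,11-dimethylspiro[5.5]undecane-3,7-dione
Conditions: Dess–Martin periodinane, NaHCO3, CH2Cl2, 0 °C → rt
Reagents that add atoms: none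
Why: Dess–Martin oxidation of the hindered secondary alcohol removes the C7 stereocentre, so both epimers converge on one compound in which ring B is locally symmetric and C10 is the only stereocentre.

**Step 5**
Reactants: 7
Product: 8, (10R)-10-bromo-11,11-dimethyl-3-methylidenespiro[5.5]undecan-7-one
Conditions: Zn, CH2Br2, TiCl4, THF/CH2Cl2, 0 °C → rt (Takai–Lombardo, 1.3 equiv)
Reagents that add atoms: dibromomethane, BrCBr
Why: Takai–Lombardo methylenation is non-basic (so the γ-bromo ketone cannot cyclise to a cyclopropane through its enolate) and reacts at the unhindered C3 ketone rather than the C7 ketone, which is flanked by the spiro quaternary carbon.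

**Step 6**
Reactants: 8
Product: 9, (6R,10R)-10-bromo-3,11,11-trimethylspiro[5.5]undec-2-en-7-one
Conditions: CoCl2 (5 mol%), chiral ligand L* (6 mol%), NaBHEt3 (10 mol%), toluene, rt
Reagents that add atoms: none
Why: Cobalt-hydride desymmetrising isomerisation of an exocyclic methylidene (insertion/β-H elimination) moves the double bond into one of the two locally enantiotopic ring CH2 arms under catalyst control, which turns the spiro carbon C6 into a defined stereocentre; this is the known Co-catalysed desymmetric isomerisation of 4,4-disubstituted methylidenecyclohexanes.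

**Step 7**
Reactants: 9
Product: 11, (2S,3S,6R,10R)-3,10-dibromo-2-chloro-3,11,11-trimethylspiro[5.5]undecan-7-one, via the non-isolated trans-diaxial adduct 10, (2R,3R,6R,10R)-2,10-dibromo-3-chloro-3,11,11-trimethylspiro[5.5]undecan-7-one
Conditions: Bu4N+ BrCl2− (1.05 equiv), CH2Cl2, −40 → 0 °C; then switch to MeCN, 60 °C
Reagents that add atoms: tetrabutylammonium dichlorobromate (Bu4N+ BrCl2−, written as its Bu4NCl·BrCl components), CCCC[N+](CCCC)(CCCC)CCCC.[Cl-].ClBr
Why: Bromonium formation is reversible, and the product-determining chloride attack is Markovnikov and trans-diaxial (Fürst–Plattner) in the ring-B chair that keeps CMe2 equatorial, so Br ends up axial at C2 on the face syn to the axial C7 carbonyl and Cl axial on tertiary C3 (10); the classical thermal diaxial→diequatorial 1,2-halogen interchange through the bromonium/chloride ion pair then relieves the Br/C7 syn-diaxial strain and gives the trans-diequatorial 2-chloro-3-bromo arrangement, setting C2 and C3 relative to C6.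

**Step 8**
Reactants: 11
Product: 12, obtusane, (2S,3S,6S,10R)-3,10-dibromo-2-chloro-3,11,11-trimethyl-7-methylidenespiro[5.5]undecane
Conditions: Cp2TiMe2 (3 equiv), toluene/THF, 65 °C, dark
Reagents that add atoms: dimethyltitanocene (Petasis reagent), [CH3-].[CH3-].[Ti+4].c1cc[cH-]c1.c1cc[cH-]c1
Why: Petasis methylenation converts the hindered, enolisable C7 ketone to the exocyclic methylene without base, Lewis acid or reducing metal, so the tertiary bromide, the vicinal chloride and the secondary bromide are untouched (the C6 descriptor changes from R to S only through CIP priorities).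

## Compound list

1 | 4-methoxybenzaldehyde | COc1ccc(C=O)cc1 | starting material
2 | 5-bromo-2-methylpent-2-ene | CC(C)=CCCBr | starting material
3 | benzyl chloroformate | O=C(Cl)OCc1ccccc1 | starting material
4 | rac-benzyl 1-(4-methoxyphenyl)-5-methylhex-4-en-1-yl carbonate | COc1ccc(cc1)C(CCC=C(C)C)OC(=O)OCc1ccccc1 | intermediate
5 | benzyl (10R)-10-bromo-11,11-dimethyl-3-oxospiro[5.5]undeca-1,4-dien-7-yl carbonate (C7 epimers) | O=C(OCc1ccccc1)OC1CC[C@@H](Br)C(C)(C)C12C=CC(=O)C=C2 | intermediate
6 | (10R)-10-bromo-7-hydroxy-11,11-dimethylspiro[5.5]undecan-3-one (C7 epimers) | OC1CC[C@@H](Br)C(C)(C)C12CCC(=O)CC2 | intermediate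
7 | (10R)-10-bromo-11,11-dimethylspiro[5.5]undecane-3,7-dione | O=C1CC[C@@H](Br)C(C)(C)C12CCC(=O)CC2 | intermediate
8 | (10R)-10-bromo-11,11-dimethyl-3-methylidenespiro[5.5]undecan-7-one | O=C1CC[C@@H](Br)C(C)(C)C12CCC(=C)CC2 | intermediate
9 | (6R,10R)-10-bromo-3,11,11-trimethylspiro[5.5]undec-2-en-7-one | O=C1CC[C@@H](Br)C(C)(C)[C@]12CCC(C)=CC2 | intermediate
10 | (2R,3R,6R,10R)-2,10-dibromo-3-chloro-3,11,11-trimethylspiro[5.5]undecan-7-one (diaxial adduct, not isolated) | O=C1CC[C@@H](Br)C(C)(C)[C@]12CC[C@@](C)(Cl)[C@H](Br)C2 | intermediate
11 | (2S,3S,6R,10R)-3,10-dibromo-2-chloro-3,11,11-trimethylspiro[5.5]undecan-7-one | O=C1CC[C@@H](Br)C(C)(C)[C@]12CC[C@](C)(Br)[C@@H](Cl)C2 | intermediate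
12 | obtusane, (2S,3S,6S,10R)-3,10-dibromo-2-chloro-3,11,11-trimethyl-7-methylidenespiro[5.5]undecane | C=C1CC[C@@H](Br)C(C)(C)[C@]12CC[C@](C)(Br)[C@@H](Cl)C2 | target

## Summary

Total steps: 8. Longest linear sequence: 8.

Steps most likely to fail, each with a fallback that changes the approach:

1. **Step 2, dearomative bromo-spirocyclisation.** Risks are elimination or intermolecular capture of the bromonium, 1,2-shift of the spiro cation, and modest ee. Fallback: make the bromonium stereospecifically rather than catalytically. Sharpless dihydroxylation of 4, conversion to the epoxide, and bromide opening at C10 give an enantioenriched 10-bromo-11-ol. Ionising its tertiary centre in HFIP then lets the neighbouring bromide deliver a configurationally defined bromonium for the same ipso capture.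
2. **Step 6, desymmetrising isomerisation.** Risks are incompatibility of the Co–H catalyst with the alkyl bromide or ketone, and weak discrimination of the two arms. Fallback: select the arm at the diketone stage by enamine-catalysed enantioselective α-bromination of 7 at the unhindered C3 ketone. MeCeCl2 addition at C3 and Zn/AcOH reductive elimination of the resulting β-bromo alcohol then give the same alkene 9; the C2/C3 configurations are erased and only the C6 choice is carried through.
3. **Step 7, BrCl addition and halogen interchange.** Risks are anti-Markovnikov opening of the bromonium on the other face (which would end at the diequatorial 2-bromo-3-chloro isomer) and an interchange equilibrium that does not favour 11. Fallback: introduce the halogens one at a time through the epoxide. mCPBA epoxidises 9 on the face anti to the axial C7 carbonyl. Acid-mediated bromide opening at the tertiary carbon (inversion at C3) gives the trans-diequatorial 3-bromo-2-ol. SOCl2 in dioxane then replaces the C2 hydroxyl by chloride with retention (SNi, or double inversion through the bromonium).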